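3 questions are put on this flask; they stand here with the runs made before it.

| flask | substrate | reagent in the second phase | remark | time | volume of the second phase over the first |
|---|---|---|---|---|---|
| ochre | 46 mM | 34 mM | run made earlier |  |  |
| red | 46 mM | 140 mM | run made earlier |  |  |
| green | 23 mM | 69 mM | run made earlier |  |  |
| flask | 46 mM | 69.0 mM |  | 6.0 min | 1.0 |

| run | time / min | target / % |
|---|---|---|
| ochre | 0.500 | 2 |
| ochre | 1.33 | 4 |
| ochre | 3.00 | 5 |
| ochre | 8.00 | 15 |
| red | 0.500 | 0 |
| red | 1.33 | 5 |
| red | 3.00 | 12 |
| red | 8.00 | 21 |
| green | 2.00 | 4 |
| green | 4.00 | 16 |
| green | 5.00 | 15 |
| green | 8.00 | 20 |

(scatter of a reading: 2 percentage points)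

* amount of target at 6.0 min, in percent of the substrate charged
* the change that raises the amount of target at 6.0 min, in percent of the substrate charged most ("none" if none brings more than 2 percentage points) (east / west / none)
* amount of target at 6.0 min, in percent of the substrate charged, after west

- in the second phase: reagent in the second phase; everything else is in the first
- charges count per volume of the first phase; a concentration in a rate is the amount of a species over the volume of its own phase; every rate counts per litre of the first phase
- the earlier runs were read with a standard deviation of 2 percentage points
- the earlier runs hold the two phases in the same ratio of volumes as the flask asked about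

What do you carry from the runs? A half-life, read from each last reading at 8.00 min as if the loss were pseudo-first-order at a fixed reagent charge: ochre gives 34.1 min, red 23.5 min.

Why those two runs? They hold the flask's substrate charge, 46 mM, and the flask's reagent is twice ochre's, while red's is twice the flask's. So their geometric mean, 28.3 min, is my half-life of the charge toward target, the time in which the fraction of the charge not yet turned into target falls by a factor of 2.

And the flask? 6.0 min is 0.212 half-lives, so I expect a fraction 13.7 % as target.

The changes? East puts the reagent at 138 mM, next to red, so it takes red's half-life and gives 16.2 %, a gain of 2.6 percentage points, which is more than 2 points. No run varies the transfer coefficient, so I put no number on west and have no ranking of east against it. My answer is east, the change with a reckoned gain over the margin, with west left open.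

With 2 points on each reading? Then east is a call, not a measurement.

The forecast gives 14 %, none as the best change, and 15.5 % after west, calling this “a tentative, borderline call”. It stands beside my fraction on the first answer and parts from me on the second.

The flask gives 18.6 %, east adds 5.4 points, which is more than the 3.1 points of west, and west reaches 21.7 %.

    reagent in the reaction phase ⇌ reagent in the second phase, rate k1*([reagent in the reaction phase] - [reagent in the second phase]/K1) per volume of the first phase (partition coefficient = 0.490, kL = 0.110 min⁻¹)
    reagent in the reaction phase + target → over-reaction product (k = 1.50 M⁻¹ min⁻¹)
    substrate + reagent in the reaction phase → target (k = 3.00 M⁻¹ min⁻¹)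
    substrate ⇌ dormant form (K = 0.930, k = 0.100 min⁻¹)
    reagent in the reaction phase + target → over-reacted product (k = 2.50 M⁻¹ min⁻¹)

My 0.212 half-lives counted 13.7 % leaving the charge, and the flask holds 24.5 % in target and its 2 further products together. The flask left until 25 min counts 0.883 half-lives, so 45.8 % should have left. That flask holds 58.5 % in those products: over-reacted product 25.0 %, over-reaction product 15.0 %, and target 18.5 %.

(The numbers in the tables were computed on assumed constants; noise was put on by code.)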